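**Plan**

- Locants: ring A (six-membered) is C1(Et)=C2–C3(Et, styryl)–C4(Me, C10O2H)–C5–C9; ring B (five-membered) is C5–C6(Et)=C7–C8(Me)–C9.
- Enabling feature: the carboxyl carbon C10 sits on C4, and the ring A alkene C1=C2 lies γ,δ to it across the C3–C4 bond that joins the two quaternary carbons. C3–C4 is therefore cut last, as a [3,3] shift that leads back to the δ-lactone 25 (C10–O–C1).
- Further cuts: C1–ethyl and C1–O (ethyl addition to dienyl ketone 22 with lactone closure), C3–styryl (Suzuki), C1–C2 (acetylide addition), C4–C5 (orthoester Claisen), C6–ethyl (Negishi), C9–C1 (conjugate vinylation of 2-methylcyclopentenone).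
- Forward order: ring B is built and substituted first (steps 1–7), the C9 side arm is grown into the dienyl ketone (steps 8–11), the lactone ring closes in step 12 and ring A closes last in step 13.
- Stereochemistry: C9 from the rhodium/(R)-BINAP conjugate addition; C8 by equilibration to trans; C7 by CBS reduction, relayed to C5 by the suprafacial Claisen shift; C1 by Felkin–Anh ethyl addition; C3 and C4 by transfer from C1 and the E C2=C3 alkene through a boat transition state.

Key step: step 13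

Remark: ligand and catalyst enantiomers are those predicted by the standard models for these reactions; compounds 15–25 are carried as C4 epimer mixtures because C4 becomes trigonal in 26.

**Route**

Step 1
Reactants: 1 2-methylcyclopent-2-en-1-one; 2 potassium vinyltrifluoroborate
Product: 3 (2S,3S)-3-ethenyl-2-methylcyclopentan-1-one (vinyl trans to methyl)
Conditions: [Rh(cod)2]BF4 (3 mol %), (R)-BINAP (3.3 mol %), Et3N (1 equiv), toluene/H2O 4:1, 100 °C
Reagents that add atoms: potassium vinyltrifluoroborate (2), C=C[B-](F)(F)F.[K+]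
Why: Rhodium-catalysed asymmetric 1,4-addition (Hayashi–Miyaura reaction), in which the (R)-BINAP–rhodium vinyl species should insert the enone on the face that makes C9 (S), while the α-centre C8 equilibrates under the hot basic aqueous conditions to the more stable trans arrangement.

Step 2
Reactants: 3 (2S,3S)-3-ethenyl-2-methylcyclopentan-1-one
Product: 5 (2S,3R)-3-(diethoxymethyl)-2-methylcyclopentan-1-one, via aldehyde 4 (not isolated)
Conditions: O3, CH2Cl2, −78 °C; Me2S, −78 → 23 °C; then HC(OEt)3 (1.2 equiv), EtOH, PPTS (5 mol %), 0 °C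
Reagents that add atoms: ozone, [O-][O+]=O (carbonyl oxygen of 4); triethyl orthoformate, CCOC(OCC)OCC (ethoxy groups of 5)
Why: Ozonolysis cleaves the only C=C bond to aldehyde 4, and acid-catalysed acetalisation takes the aldehyde far faster than the ring ketone (any ketal reverts on aqueous work-up), so the future C1 is masked while C8 and C9 stay in their preferred trans relation.

Step 3
Reactants: 5 (2S,3R)-3-(diethoxymethyl)-2-methylcyclopentan-1-one
Product: 7 (4R,5S)-4-(diethoxymethyl)-5-methylcyclopent-2-en-1-one, via silyl enol ether 6 (not isolated)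
Conditions: LiN(iPr)2, TMSCl, THF, −78 °C; then Pd(OAc)2 (1.05 equiv), MeCN, 23 °C
Reagents that add atoms: chlorotrimethylsilane, C[Si](C)(C)Cl (silyl group of 6 only)
Why: Kinetic deprotonation at the unhindered CH2 (C6) and O-silylation give the less substituted silyl enol ether, which Pd(OAc)2 dehydrogenates (Saegusa–Ito oxidation) to the C5=C6 enone without touching the stereocentres.

Step 4
Reactants: 7 (4R,5S)-4-(diethoxymethyl)-5-methylcyclopent-2-en-1-one
Product: 8 (4S,5S)-4-(diethoxymethyl)-2-iodo-5-methylcyclopent-2-en-1-one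
Conditions: I2 (1.5 equiv), pyridine/CH2Cl2 1:1, 0 → 23 °C
Reagents that add atoms: iodine, II
Why: α-Iodination of a cyclic enone by conjugate addition of pyridine, iodination of the resulting enolate and elimination places iodine at C6 (the descriptor at C4 changes only because iodine alters the CIP priorities).

Step 5
Reactants: 8 (4S,5S)-4-(diethoxymethyl)-2-iodo-5-methylcyclopent-2-en-1-one; 9 diethylzinc
Product: 10 (4R,5S)-4-(diethoxymethyl)-2-ethyl-5-methylcyclopent-2-en-1-one
Conditions: Et2Zn, Pd(dppf)Cl2 (5 mol %), THF, 50 °C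
Reagents that add atoms: diethylzinc (9), CC[Zn]CC
Why: Negishi cross-coupling of the alkenyl iodide with the ethylzinc reagent, the wide bite angle of dppf favouring reductive elimination over β-hydride loss, installs the C6 ethyl group.

Step 6
Reactants: 10 (4R,5S)-4-(diethoxymethyl)-2-ethyl-5-methylcyclopent-2-en-1-one
Product: 11 (1S,4R,5S)-4-(diethoxymethyl)-2-ethyl-5-methylcyclopent-2-en-1-ol (hydroxyl cis to the neighbouring methyl)
Conditions: (R)-2-methyl-CBS-oxazaborolidine (20 mol %), catecholborane (1.5 equiv), toluene, −78 °C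
Reagents that add atoms: none
Why: Corey–Bakshi–Shibata reduction, in which the (R)-oxazaborolidine (alkenyl flank as the large group) should deliver hydride to the carbonyl face anti to the C8 methyl group, so catalyst and substrate bias agree and C7 is set (S).

Step 7
Reactants: 11 (1S,4R,5S)-4-(diethoxymethyl)-2-ethyl-5-methylcyclopent-2-en-1-ol; 12 triethyl orthopropionate
Product: 15 ethyl (2RS)-2-[(1S,4R,5S)-5-(diethoxymethyl)-2-ethyl-4-methylcyclopent-2-en-1-yl]propanoate, via mixed orthoester 13 (not isolated), via ketene acetal 14 (not isolated)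
Conditions: EtC(OEt)3 (8 equiv), EtCO2H (10 mol %), 135 °C, EtOH distilled off
Reagents that add atoms: triethyl orthopropionate (12), CCC(OCC)(OCC)OCC
Why: Johnson orthoester Claisen rearrangement, in which exchange and loss of ethanol give ketene acetal 14 and its suprafacial [3,3] shift carries the configuration of the C7–O bond to the new C4–C5 bond on the same ring face (C5 trans to the C9 substituent) and moves the alkene to C6=C7, with C4 deliberately left uncontrolled.

Step 8
Reactants: 15 ethyl (2RS)-2-[(1S,4R,5S)-5-(diethoxymethyl)-2-ethyl-4-methylcyclopent-2-en-1-yl]propanoate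
Product: 16 ethyl (2RS)-2-[(1S,4R,5S)-2-ethyl-5-formyl-4-methylcyclopent-2-en-1-yl]propanoate
Conditions: 1 M aq. HCl, THF, 0 → 23 °C
Reagents that add atoms: water, O
Why: Acid-catalysed acetal hydrolysis frees the aldehyde while ester and trisubstituted alkene are inert, and C9 already holds its most stable all-trans orientation, so enolisation cannot erode it.

Step 9
Reactants: 16 ethyl (2RS)-2-[(1S,4R,5S)-2-ethyl-5-formyl-4-methylcyclopent-2-en-1-yl]propanoate; 17 but-1-yne
Product: 18 ethyl (2RS)-2-[(1S,4R,5S)-2-ethyl-5-[(1RS)-1-hydroxypent-2-yn-1-yl]-4-methylcyclopent-2-en-1-yl]propanoate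
Conditions: n-BuLi, THF, −78 °C (17 to lithium but-1-ynide); then 16, −78 °C; aq. NH4Cl
Reagents that add atoms: but-1-yne (17), CCC#C
Why: 1,2-Addition of the lithium acetylide to the aldehyde at −78 °C, where the hindered ester does not react; the carbinol configuration is irrelevant because it is oxidised in step 11.

Step 10
Reactants: 18 ethyl (2RS)-2-[(1S,4R,5S)-2-ethyl-5-[(1RS)-1-hydroxypent-2-yn-1-yl]-4-methylcyclopent-2-en-1-yl]propanoate; 19 (E)-(2-bromoethenyl)benzene
Product: 21 ethyl (2RS)-2-[(1S,4R,5S)-2-ethyl-5-[(1RS,2E,4E)-3-ethyl-1-hydroxy-5-phenylpenta-2,4-dien-1-yl]-4-methylcyclopent-2-en-1-yl]propanoate, via alkenylborane 20 (not isolated)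
Conditions: Cy2BH (2.2 equiv, from BH3·SMe2 and cyclohexene), THF, 0 → 23 °C; then 19, Pd(PPh3)4 (5 mol %), 3 M aq. K3PO4, 50 °C
Reagents that add atoms: dicyclohexylborane, B(C1CCCCC1)C1CCCCC1 (boron groups of 20 only); (E)-(2-bromoethenyl)benzene (19), Br/C=C/c1ccccc1
Why: syn-Hydroboration should place boron on C3, the alkyne carbon remote from the branched O-borylated carbinol, and Suzuki–Miyaura coupling with retention at both partners then gives the (2E,4E)-diene with ethyl cis and styryl trans to C1, the geometry the key step needs.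

Step 11
Reactants: 21 ethyl (2RS)-2-[(1S,4R,5S)-2-ethyl-5-[(1RS,2E,4E)-3-ethyl-1-hydroxy-5-phenylpenta-2,4-dien-1-yl]-4-methylcyclopent-2-en-1-yl]propanoate
Product: 22 ethyl (2RS)-2-[(1S,4R,5S)-2-ethyl-5-[(2E,4E)-3-ethyl-5-phenylpenta-2,4-dienoyl]-4-methylcyclopent-2-en-1-yl]propanoate
Conditions: MnO2 (activated, excess), CH2Cl2, 23 °C
Reagents that add atoms: none
Why: Manganese dioxide oxidation of the doubly allylic alcohol gives the dienyl ketone under neutral conditions that leave the diene geometry, the ester and the all-trans ring untouched.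

Step 12
Reactants: 22 ethyl (2RS)-2-[(1S,4R,5S)-2-ethyl-5-[(2E,4E)-3-ethyl-5-phenylpenta-2,4-dienoyl]-4-methylcyclopent-2-en-1-yl]propanoate; 23 ethylmagnesium bromide
Product: 25 (1S,4RS,4aS,7R,7aS)-1,5-diethyl-1-[(1E,3E)-2-ethyl-4-phenylbuta-1,3-dien-1-yl]-4,7-dimethyl-4,4a,7,7a-tetrahydrocyclopenta[c]pyran-3(1H)-one, via hydroxy ester 24 (not isolated)
Conditions: EtMgBr (1.2 equiv), CeCl3 (1.3 equiv), THF, −78 °C; then 23 °C
Reagents that add atoms: ethylmagnesium bromide (23), CC[Mg]Br
Why: Cerium chloride-mediated Grignard 1,2-addition suppresses enolisation and conjugate addition, and by the Felkin–Anh model ethyl should attack anti to the bulkier C5 branch with C8 inside, giving the (S)-configured tertiary alkoxide, which closes the δ-lactone by acyl substitution at the ester on warming.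

Step 13
Reactants: 25 (1S,4RS,4aS,7R,7aS)-1,5-diethyl-1-[(1E,3E)-2-ethyl-4-phenylbuta-1,3-dien-1-yl]-4,7-dimethyl-4,4a,7,7a-tetrahydrocyclopenta[c]pyran-3(1H)-one
Product: 28 spiculoic acid B [(1R,3aR,4R,5S,7aS)-3,5,7-triethyl-1,4-dimethyl-5-[(E)-2-phenylethenyl]-3a,4,5,7a-tetrahydro-1H-indene-4-carboxylic acid], via silyl ketene acetal 26 (not isolated), via silyl ester 27 (not isolated)
Conditions: LiN(iPr)2 (1.3 equiv), TBSCl (1.5 equiv), THF/DMPU, −78 °C; then toluene, 90 °C; then AcOH/THF/H2O, 23 °C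
Reagents that add atoms: tert-butyldimethylsilyl chloride, CC(C)(C)[Si](C)(C)Cl (silyl group of 26 and 27 only)
Why: LiN(iPr)2 removes the lone α-hydrogen at C4 and silylation locks the enolate as the cyclic ketene acetal 26, whose O–C1 bond is allylic to C2=C3, so a concerted suprafacial [3,3] sigmatropic shift forms C3–C4, breaks C1–O and leaves the C1=C2 alkene and silyl ester 27, which is hydrolysed on work-up. The closest known reaction is the ring-contracting Ireland–Claisen rearrangement of silyl ketene acetals of lactones that carry an alkenyl group on the carbinol carbon, which gives cycloalkene carboxylic acids. Ring A is closed by this C3–C4 bond through a boat-like, bicyclo[2.2.2]-type transition state (bridges O–C10, C5–C9 and C2=C3 between C1 and C4), the only topology a six-membered lactone allows. C4 is controlled by C1: the dienyl arm lies on the lactone face syn to C6 and anti to H5, so C3 bonds to that face of the planar ketene acetal and the carboxyl group ends cis to H5. C3 is controlled by the E geometry of C2=C3 inside the enforced boat, which puts ethyl on the side of the C4 methyl group and styryl on the side of the carboxyl group. The step needs bonding at C3 rather than ionisation of the tertiary C1–O bond or attack at the styryl terminus, which the short C5–C9 tether (only C3 can reach C4) and the ring-fixed ketene acetal geometry should secure, while the intramolecular setting and the new C=O bond offset the crowding of two fully substituted termini.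

**Compound list**

1 | 2-methylcyclopent-2-en-1-one | CC1=CCCC1=O | starting material
2 | potassium vinyltrifluoroborate | C=C[B-](F)(F)F.[K+] | starting material
3 | (2S,3S)-3-ethenyl-2-methylcyclopentan-1-one | O=C1CC[C@@H](C=C)[C@@H]1C | intermediate
4 | (1R,2S)-2-methyl-3-oxocyclopentane-1-carbaldehyde | O=C1CC[C@@H](C=O)[C@@H]1C | intermediate
5 | (2S,3R)-3-(diethoxymethyl)-2-methylcyclopentan-1-one | O=C1CC[C@@H](C(OCC)OCC)[C@@H]1C | intermediate
6 | {[(4R,5S)-4-(diethoxymethyl)-5-methylcyclopent-1-en-1-yl]oxy}trimethylsilane | C[Si](C)(C)OC1=CC[C@@H](C(OCC)OCC)[C@@H]1C | intermediate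
7 | (4R,5S)-4-(diethoxymethyl)-5-methylcyclopent-2-en-1-one | O=C1C=C[C@@H](C(OCC)OCC)[C@@H]1C | intermediate
8 | (4S,5S)-4-(diethoxymethyl)-2-iodo-5-methylcyclopent-2-en-1-one | O=C1C(I)=C[C@@H](C(OCC)OCC)[C@@H]1C | intermediate
9 | diethylzinc | CC[Zn]CC | starting material
10 | (4R,5S)-4-(diethoxymethyl)-2-ethyl-5-methylcyclopent-2-en-1-one | O=C1C(CC)=C[C@@H](C(OCC)OCC)[C@@H]1C | intermediate
11 | (1S,4R,5S)-4-(diethoxymethyl)-2-ethyl-5-methylcyclopent-2-en-1-ol | O[C@@H]1C(CC)=C[C@@H](C(OCC)OCC)[C@@H]1C | intermediate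
12 | triethyl orthopropionate (1,1,1-triethoxypropane) | CCC(OCC)(OCC)OCC | starting material
13 | 1-{[(1S,4R,5S)-4-(diethoxymethyl)-2-ethyl-5-methylcyclopent-2-en-1-yl]oxy}-1,1-diethoxypropane (mixed orthoester) | CCC(OCC)(OCC)O[C@@H]1C(CC)=C[C@@H](C(OCC)OCC)[C@@H]1C | intermediate
14 | (1S,4R,5S)-4-(diethoxymethyl)-1-[(1-ethoxyprop-1-en-1-yl)oxy]-2-ethyl-5-methylcyclopent-2-ene (ketene acetal) | CC=C(OCC)O[C@@H]1C(CC)=C[C@@H](C(OCC)OCC)[C@@H]1C | intermediate
15 | ethyl (2RS)-2-[(1S,4R,5S)-5-(diethoxymethyl)-2-ethyl-4-methylcyclopent-2-en-1-yl]propanoate | CCOC(=O)C(C)[C@H]1C(CC)=C[C@@H](C)[C@@H]1C(OCC)OCC | intermediate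
16 | ethyl (2RS)-2-[(1S,4R,5S)-2-ethyl-5-formyl-4-methylcyclopent-2-en-1-yl]propanoate | CCOC(=O)C(C)[C@H]1C(CC)=C[C@@H](C)[C@@H]1C=O | intermediate
17 | but-1-yne | CCC#C | starting material
18 | ethyl (2RS)-2-[(1S,4R,5S)-2-ethyl-5-[(1RS)-1-hydroxypent-2-yn-1-yl]-4-methylcyclopent-2-en-1-yl]propanoate | CCOC(=O)C(C)[C@H]1C(CC)=C[C@@H](C)[C@@H]1C(O)C#CCC | intermediate
19 | (E)-(2-bromoethenyl)benzene | Br/C=C/c1ccccc1 | starting material
20 | ethyl (2RS)-2-[(1S,4R,5S)-5-{(1RS,2Z)-3-(dicyclohexylboranyl)-1-[(dicyclohexylboranyl)oxy]pent-2-en-1-yl}-2-ethyl-4-methylcyclopent-2-en-1-yl]propanoate | CCOC(=O)C(C)[C@H]1C(CC)=C[C@@H](C)[C@@H]1C(OB(C2CCCCC2)C2CCCCC2)/C=C(CC)/B(C2CCCCC2)C2CCCCC2 | intermediate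
21 | ethyl (2RS)-2-[(1S,4R,5S)-2-ethyl-5-[(1RS,2E,4E)-3-ethyl-1-hydroxy-5-phenylpenta-2,4-dien-1-yl]-4-methylcyclopent-2-en-1-yl]propanoate | CCOC(=O)C(C)[C@H]1C(CC)=C[C@@H](C)[C@@H]1C(O)/C=C(CC)/C=C/c2ccccc2 | intermediate
22 | ethyl (2RS)-2-[(1S,4R,5S)-2-ethyl-5-[(2E,4E)-3-ethyl-5-phenylpenta-2,4-dienoyl]-4-methylcyclopent-2-en-1-yl]propanoate | CCOC(=O)C(C)[C@H]1C(CC)=C[C@@H](C)[C@@H]1C(=O)/C=C(CC)/C=C/c2ccccc2 | intermediate
23 | ethylmagnesium bromide | CC[Mg]Br | starting material
24 | ethyl (2RS)-2-[(1S,4R,5S)-2-ethyl-5-[(3S,4E,6E)-5-ethyl-3-hydroxy-7-phenylhepta-4,6-dien-3-yl]-4-methylcyclopent-2-en-1-yl]propanoate (formed as its alkoxide) | CCOC(=O)C(C)[C@H]1C(CC)=C[C@@H](C)[C@@H]1[C@@](O)(CC)/C=C(CC)/C=C/c2ccccc2 | intermediate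
25 | (1S,4RS,4aS,7R,7aS)-1,5-diethyl-1-[(1E,3E)-2-ethyl-4-phenylbuta-1,3-dien-1-yl]-4,7-dimethyl-4,4a,7,7a-tetrahydrocyclopenta[c]pyran-3(1H)-one | CC[C@]1(/C=C(CC)/C=C/c3ccccc3)OC(=O)C(C)[C@H]2C(CC)=C[C@@H](C)[C@H]12 | intermediate
26 | O-tert-butyldimethylsilyl ketene acetal of 25 (C4=C10 double bond, other centres as in 25) | CC[C@]1(/C=C(CC)/C=C/c3ccccc3)OC(O[Si](C)(C)C(C)(C)C)=C(C)[C@H]2C(CC)=C[C@@H](C)[C@H]12 | intermediate
27 | tert-butyldimethylsilyl ester of 28 | CCC1=C[C@@](/C=C/c2ccccc2)(CC)[C@](C)(C(=O)O[Si](C)(C)C(C)(C)C)[C@H]2C(CC)=C[C@@H](C)[C@H]12 | intermediate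
28 | spiculoic acid B, (1R,3aR,4R,5S,7aS)-3,5,7-triethyl-1,4-dimethyl-5-[(E)-2-phenylethenyl]-3a,4,5,7a-tetrahydro-1H-indene-4-carboxylic acid | CCC1=C[C@@](/C=C/c2ccccc2)(CC)[C@](C)(C(=O)O)[C@H]2C(CC)=C[C@@H](C)[C@H]12 | target

**Step count**

Total steps: 13. Longest linear sequence: 13 steps (1 to 28); all other inputs are commercial reagents.

**Steps most likely to fail**

Step 13. On heating, heterolysis of the tertiary, pentadienylic C1–O bond of ketene acetal 26 may outrun the congested boat shift, leading to elimination or to scrambling of C1 and of the C2=C3 geometry; enolisation at the hindered C4 may also stay incomplete. The fallback sets out from aldehyde 16 and rejoins at 28. It makes the C3–C4 bond by an acyclic Ireland–Claisen rearrangement through an unstrained chair and closes ring A afterwards by ring-closing metathesis at C1=C2. EtMgBr at −78 °C converts 16 into ethyl (2RS)-2-[(1S,4R,5S)-2-ethyl-5-(1-hydroxypropyl)-4-methylcyclopent-2-en-1-yl]propanoate F1. Dess–Martin periodinane oxidises it to ethyl (2RS)-2-[(1S,4R,5S)-2-ethyl-4-methyl-5-propanoylcyclopent-2-en-1-yl]propanoate F2. Wittig methylenation (Ph3P=CH2) gives ethyl (2RS)-2-[(1S,4R,5S)-5-(but-1-en-2-yl)-2-ethyl-4-methylcyclopent-2-en-1-yl]propanoate F3, and LiOH gives (2RS)-2-[(1S,4R,5S)-5-(but-1-en-2-yl)-2-ethyl-4-methylcyclopent-2-en-1-yl]propanoic acid F4. In parallel, the styryl cuprate from 19 (t-BuLi, CuI) adds syn to ethyl pent-2-ynoate to give ethyl (2E,4E)-3-ethyl-5-phenylpenta-2,4-dienoate F5, which i-Bu2AlH reduces to (2E,4E)-3-ethyl-5-phenylpenta-2,4-dien-1-ol F6. Esterification of F4 with F6 (EDC, DMAP) gives (2E,4E)-3-ethyl-5-phenylpenta-2,4-dien-1-yl (2RS)-2-[(1S,4R,5S)-5-(but-1-en-2-yl)-2-ethyl-4-methylcyclopent-2-en-1-yl]propanoate F7. LiN(iPr)2/TMSCl and warming then give, by Ireland–Claisen rearrangement, (2R,3R)-2-[(1R,4R,5S)-5-(but-1-en-2-yl)-2-ethyl-4-methylcyclopent-2-en-1-yl]-3-ethyl-2-methyl-3-[(E)-2-phenylethenyl]pent-4-enoic acid F8, and the second-generation Grubbs catalyst closes ring A to 28 with loss of ethene. The price is that C3 and C4 then rest on ketene acetal geometry and on the facial bias of C5 instead of on C1, so diastereomers may have to be separated.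

Step 12. The branches at C5 and C8 are both secondary, so facial discrimination at the dienyl ketone may be low; 1,6-addition along the dienone or attack of surplus ethyl reagent on the freshly formed lactone may also intervene. The fallback sets out from 18 and rejoins at 24. Ethyl is added before the diene is built, to a slimmer alkynyl ketone, and the lactone is closed in a separate base-only operation. MnO2 oxidises 18 to ethyl (2RS)-2-[(1S,4R,5S)-2-ethyl-4-methyl-5-(pent-2-ynoyl)cyclopent-2-en-1-yl]propanoate F9. EtMgBr/CeCl3 at −78 °C with a cold acetic acid quench gives ethyl (2RS)-2-[(1S,4R,5S)-2-ethyl-5-[(3S)-3-hydroxyhept-4-yn-3-yl]-4-methylcyclopent-2-en-1-yl]propanoate F10. Dicyclohexylborane then adds with boron at C3, now next to a quaternary carbon, to give ethyl (2RS)-2-[(1S,4R,5S)-5-[(3S,4Z)-5-(dicyclohexylboranyl)-3-hydroxyhept-4-en-3-yl]-2-ethyl-4-methylcyclopent-2-en-1-yl]propanoate F11. Suzuki–Miyaura coupling with 19 in the same flask gives hydroxy ester 24, which KN(SiMe3)2 in THF at 0 °C closes to 25.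

Step 1. Insertion of the α-substituted enone into the rhodium–vinyl bond may be slow, so that protodeboronation of 2 wins, or the enantioselectivity may erode. The fallback sets out from 1 and rejoins at 3. It replaces catalytic asymmetric induction by racemic conjugate addition and resolution. CuBr·SMe2-catalysed addition of vinylmagnesium bromide in the presence of TMSCl, followed by acidic work-up, gives racemic trans-3-ethenyl-2-methylcyclopentan-1-one F12. The lithium salt of (S)-N,S-dimethyl-S-phenylsulfoximine adds to the ketone. The adduct of the wanted enantiomer, (1R,2S,3S)-3-ethenyl-2-methyl-1-{[(S)-N-methyl-S-phenylsulfonimidoyl]methyl}cyclopentan-1-ol F13, is separated by chromatography from its diastereomer (1S,2R,3R)-3-ethenyl-2-methyl-1-{[(S)-N-methyl-S-phenylsulfonimidoyl]methyl}cyclopentan-1-ol F14. Thermolysis of F13 in refluxing toluene returns enantiopure 3 (sulfoximine resolution of ketones).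

Further compounds
F1 | step 13 | ethyl (2RS)-2-[(1S,4R,5S)-2-ethyl-5-(1-hydroxypropyl)-4-methylcyclopent-2-en-1-yl]propanoate | CCOC(=O)C(C)[C@H]1C(CC)=C[C@@H](C)[C@@H]1C(O)CC
F2 | step 13 | ethyl (2RS)-2-[(1S,4R,5S)-2-ethyl-4-methyl-5-propanoylcyclopent-2-en-1-yl]propanoate | CCOC(=O)C(C)[C@H]1C(CC)=C[C@@H](C)[C@@H]1C(=O)CC
F3 | step 13 | ethyl (2RS)-2-[(1S,4R,5S)-5-(but-1-en-2-yl)-2-ethyl-4-methylcyclopent-2-en-1-yl]propanoate | CCOC(=O)C(C)[C@H]1C(CC)=C[C@@H](C)[C@@H]1C(=C)CC
F4 | step 13 | (2RS)-2-[(1S,4R,5S)-5-(but-1-en-2-yl)-2-ethyl-4-methylcyclopent-2-en-1-yl]propanoic acid | OC(=O)C(C)[C@H]1C(CC)=C[C@@H](C)[C@@H]1C(=C)CC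
F5 | step 13 | ethyl (2E,4E)-3-ethyl-5-phenylpenta-2,4-dienoate | CCOC(=O)/C=C(CC)/C=C/c1ccccc1
F6 | step 13 | (2E,4E)-3-ethyl-5-phenylpenta-2,4-dien-1-ol | OC/C=C(CC)/C=C/c1ccccc1
F7 | step 13 | (2E,4E)-3-ethyl-5-phenylpenta-2,4-dien-1-yl (2RS)-2-[(1S,4R,5S)-5-(but-1-en-2-yl)-2-ethyl-4-methylcyclopent-2-en-1-yl]propanoate | C(/C=C(CC)/C=C/c2ccccc2)OC(=O)C(C)[C@H]1C(CC)=C[C@@H](C)[C@@H]1C(=C)CC
F8 | step 13 | (2R,3R)-2-[(1R,4R,5S)-5-(but-1-en-2-yl)-2-ethyl-4-methylcyclopent-2-en-1-yl]-3-ethyl-2-methyl-3-[(E)-2-phenylethenyl]pent-4-enoic acid | C=C[C@](CC)(/C=C/c2ccccc2)[C@](C)(C(=O)O)[C@H]1C(CC)=C[C@@H](C)[C@@H]1C(=C)CC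
F9 | step 12 | ethyl (2RS)-2-[(1S,4R,5S)-2-ethyl-4-methyl-5-(pent-2-ynoyl)cyclopent-2-en-1-yl]propanoate | CCOC(=O)C(C)[C@H]1C(CC)=C[C@@H](C)[C@@H]1C(=O)C#CCC
F10 | step 12 | ethyl (2RS)-2-[(1S,4R,5S)-2-ethyl-5-[(3S)-3-hydroxyhept-4-yn-3-yl]-4-methylcyclopent-2-en-1-yl]propanoate | CCOC(=O)C(C)[C@H]1C(CC)=C[C@@H](C)[C@@H]1[C@@](O)(CC)C#CCC
F11 | step 12 | ethyl (2RS)-2-[(1S,4R,5S)-5-[(3S,4Z)-5-(dicyclohexylboranyl)-3-hydroxyhept-4-en-3-yl]-2-ethyl-4-methylcyclopent-2-en-1-yl]propanoate | CCOC(=O)C(C)[C@H]1C(CC)=C[C@@H](C)[C@@H]1[C@@](O)(CC)/C=C(CC)/B(C2CCCCC2)C2CCCCC2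
F12 | step 1 | racemic trans-3-ethenyl-2-methylcyclopentan-1-one | O=C1CC[C@@H](C=C)[C@@H]1C.O=C1CC[C@H](C=C)[C@H]1C
F13 | step 1 | (1R,2S,3S)-3-ethenyl-2-methyl-1-{[(S)-N-methyl-S-phenylsulfonimidoyl]methyl}cyclopentan-1-ol | C=C[C@@H]1CC[C@](O)(C[S@@](=O)(=NC)c2ccccc2)[C@H]1C
F14 | step 1 | (1S,2R,3R)-3-ethenyl-2-methyl-1-{[(S)-N-methyl-S-phenylsulfonimidoyl]methyl}cyclopentan-1-ol | C=C[C@H]1CC[C@@](O)(C[S@@](=O)(=NC)c2ccccc2)[C@@H]1C
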